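## The problem

The target, 5,7,8-trihydroxy-3-(3-hydroxy-4,5-dimethoxyphenyl)-6-methoxy-4H-chromen-4-one (31), is an isoflavone: rings A and C are fused along C4a–C8a in a chromen-4-one, and ring B sits on C3. It has no stereogenic element, so nothing has to be set or relayed; the only stereocentres in the plan are sp3 carbons that vanish on aromatisation. The difficulty is ring A, in which every carbon is substituted: C5, C6, C7, C8 and C8a each carry oxygen, and these five neighbouring oxygens must end in three different states (free OH at C5, C7 and C8, a methyl ether at C6, the ring C ether O1 at C8a). Ring B repeats the question on a small scale (3'-OH beside 4'- and 5'-OMe). The free compound is at once a 5,8-hydroquinone and a 7,8-catechol and will oxidise in air, fastest as a phenoxide, so the hydroxyls should be unmasked last and without base. The methyl ethers at C6 and C4' are flanked by oxygen and would be at risk under the strong Lewis acids used for exhaustive dealkylation, which points to benzyl ethers and hydrogenolysis. C4a, the only ring A carbon without oxygen, lies between two oxygen-bearing carbons, so the C4–C4a bond must be made at a hindered, if electron-rich, site. The enabling feature is that ring A without ring C is a benzene with one C–H (C4a) whose neighbours C5 and C8a bear oxygen (a resorcinol), while C6–C7–C8 is a run of three oxygenated carbons: a four-carbon trialkoxy vinylketene (C5 to C8, C5 as ketene carbon) and a two-carbon ynol ether (C4a, C8a) give exactly this pattern, with the C5 and C8a oxygens born in different states.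

## Retrosynthesis

**31 from 30.** The four O–benzyl bonds (C5, C7, C8, C3') are cut first. Benzyl is the one group that leaves all four oxygens in a single neutral, reducing operation, which suits the air-sensitive polyphenol; acid- or Lewis-acid-labile groups would endanger the flanked methyl ethers. Compound 30 is no simpler in skeleton, but it is a stable, fully masked isoflavone. The forward step must spare the C2=C3 bond and the three methyl ethers.

**30 from 28 (through 29), and 28 from 27.** The C4–C4a bond is cut. Closing ring C last at O1–C2/C2–C3 (the deoxybenzoin way) would need an intermolecular acylation at the hindered C4a, and cutting C3–C1' would need a 3-halochromone made by that same acylation. With O1–C2 already in place, the acylation becomes a six-membered ring closure onto the only free position of ring A, so no regiochemical question arises. The acid 28 comes from the methyl ester 27. The forward reaction must activate a donor-substituted acrylic acid without acids that strip benzyl ethers.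

**27 from 20 and 26.** The O1–C2 bond is cut, dividing the molecule into the ring A phenol 20 and the ring B three-carbon unit 26, two pieces of similar size. The bond is made by addition–elimination of the phenoxide on an enol tosylate; O-alkylation at a saturated carbon would leave C2–C3 at the wrong oxidation level. The forward step asks only that the phenoxide attack carbon and not sulfur.

**26 from 21.** Ring B is traced back through the arylacetate 24. The C3–C2 bond comes from formylation (24 to 26 via 25), and the acetate carbon from one-carbon homologation of the aldehyde (22 to 23 to 24), after benzylation of the commercial phenol 21 to 22. The 3'-oxygen is benzyl from the start and needs no later adjustment.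

**20 from 18.** No skeletal bond is cut. Compound 18 has free OH at C5 and a silyl ether at C8a, the reverse of what ring C construction needs, so the two oxygens exchange roles by benzylation (19) and desilylation (20). These two steps are the price of the key step, and they are where its differentiation of C5 from C8a is used.

**18 from 5 and 13 (key disconnection).** Ring A is opened at C4a–C5 and C8–C8a into the cyclobutenone 5 (C5 as carbonyl, C6 as the sp3 methoxy carbon, C7 and C8 as the benzyloxy alkene) and the silyloxyalkyne 13 (C4a–H and C8a–O). Stepwise oxygenation of a benzene would need a long series of directed substitutions and protecting-group exchanges; this cut delivers all six ring carbons with every oxygen in its final or a distinguishable state. A hexasubstituted benzene becomes a four-membered ring with two kinds of oxygen plus a two-carbon alkyne. The forward reaction must join the alkyne to the ketene with the CH carbon on the carbonyl carbon.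

**5 from 1 and 2.** The cyclobutenone goes back through methylation of the alcohol 4 and hydride reduction of one carbonyl of dibenzyl squarate 3, the diester formed from squaric acid 1 and two molecules of benzyl alcohol 2. Because 3 is symmetric, the reduction has no regiochemistry to control, and the reduced carbon becomes C6 with its own, different oxygen substituent.

**13 from 6 and 7.** The alkyne is traced back to the bromovinyl ether 11 (via 12), and that to the vinyl ether 9 (via 10), which is the O-silylated enolate 8 released from tetrahydrofuran 6 by butyllithium and trapped with 7. This avoids the unsubstituted ynolate anion, for which no convenient source exists.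

## Roads not taken

**Alternative 1:** carbon monoxide as C4.
- Cut: both bonds to the carbonyl carbon, C4a–C4 and C4–C3.
- Forward key step: PdCl2(PPh3)2 (divalent palladium, reduced in the flask to zerovalent palladium), K2CO3 and CO would join the ring A iodide A2 to the ring B vinylboronate A3 and give the diaryl propenone A1.
- Merits: the two aromatic halves meet late, under neutral conditions, and no electrophilic acylation of a benzyl-protected ring is needed.
- Weak points: the C–I bond of A2 lies between two alkoxy groups on a hexasubstituted ring, so oxidative addition and CO insertion are slow and direct coupling without CO can compete. A3 is an α-arylvinylboron compound prone to protodeboronation. A1 is a reactive enone that still needs unmasking of the C8a oxygen, ring closure by conjugate addition and a dehydrogenation before hydrogenolysis. Above all, A2 already contains the five differentiated oxygens of ring A plus iodine, so the hardest part of the problem is only moved into its preparation.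
- Comparison: in convergence and mildness at the coupling stage this road is better. The chosen plan sets against it that ring A, with all five oxygens told apart, is made in one step from a symmetric four-membered ring.

**Alternative 2:** ring A annulated last onto a pyranone.
- Cut: through ring A between C8 and C8a, with C4a–C5 made beforehand by adding the lithiated pyranone A7 to the mixed squarate A6.
- Forward key step: heating the adduct A5 would open the cyclobutenone to a dienylketene whose ketene carbon closes onto the pyranone CH carbon; enolisation would give the isoflavone A4 with 5-OH and 8-OH already free.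
- Merits: rings B and C arrive as one block, the ring expansion is intramolecular, and A4 is only an acidolysis and a hydrogenolysis from 31, so this is the shortest of the four routes.
- Weak points: A6 has two different carbonyl groups, and the organolithium must choose the one next to the methoxy carbon, for which only the bulk of the tert-butoxy group speaks. A7 is a metalated, doubly vinylogous ester, liable to add to itself or open. A4 forms as a free hydroquinone at high temperature, next to a tert-butyl ether that can be lost by elimination.
- Comparison: in step count this road is clearly better. The chosen plan sets against it a symmetric squarate (no regiochemical choice in any nucleophilic step), no fragile organometallic, and a polyphenol that stays masked until the last step.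

**Alternative 3:** ring C closed at O1–C8a through a quinone.
- Cut: the O1–C8a bond, with C8a carried as C–H.
- Forward key step: (NH4)2Ce(NO3)6 (tetravalent cerium) in aqueous acetonitrile would turn the 2,5-dimethoxyaryl ketone A9 into the acylquinone A10, whose side-chain enol oxygen adds to C8a; tautomerisation returns ring A as the hydroquinone in A8.
- Merits: ring A needs only four oxygens at the outset, the C5 and C8 hydroxyls need no protecting-group logic because they are the quinone oxygens, and A8 is one hydrogenolysis from 31.
- Weak points: a one-electron oxidant must act on ring A of A9 in the presence of the electron-rich ring B and an enol. A10 offers the alkoxy-bearing C6 and C7 as further electrophilic sites to water. A8 is more easily oxidised than A9 and can be overoxidised by the same reagent. The arene of A9 still needs a benzyl ether at C7 distinguished from methyl ethers at C5, C6 and C8 by classical substitution chemistry.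
- Comparison: in the length of the last stage this road is at least as good. The chosen plan sets against it that it is redox-neutral throughout, never exposes ring B or a free phenol to an oxidant, and builds the substitution pattern instead of correcting it.

Key step: step 7

Remark on the chemistry: compounds 26–29 are drawn as the Z isomers expected from the chelated enolate 25 (oxygen substituent on C3 cis to the carboxyl carbon); an E isomer would reach the same isoflavone, because the activated acyl group in 29 allows rotation about C2=C3.

## Route

Step 1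
Reactants: 1 squaric acid (3,4-dihydroxycyclobut-3-ene-1,2-dione); 2 benzyl alcohol (two equivalents are incorporated)
Product: 3 dibenzyl squarate (3,4-bis(benzyloxy)cyclobut-3-ene-1,2-dione)
Conditions: BnOH (3 equiv), toluene, reflux, Dean–Stark
Reagents that add atoms: benzyl alcohol (the second equivalent of 2), OCc1ccccc1
Why: Squaric acid is a strong vinylogous acid whose two hydroxyls are each esterified by one molecule of benzyl alcohol when water is removed azeotropically (Fischer-type esterification, as for other dialkyl squarates); the symmetric diester makes the future C7 and C8 oxygens identical, so no regiochemical question arises later.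

Step 2
Reactants: 3 dibenzyl squarate
Product: 4 2,3-bis(benzyloxy)-4-hydroxycyclobut-2-en-1-one (racemic)
Conditions: LiAlH(OtBu)3, THF, −78 → −20 °C; H2O quench
Reagents that add atoms: none
Why: The bulky, mild hydride adds 1,2 to one of the two equivalent carbonyl groups, and the aluminium alkoxide is not reduced further at low temperature (mono-reduction of a dialkyl squarate); the new stereocentre is racemic and is destroyed in step 7.

Step 3
Reactants: 4 2,3-bis(benzyloxy)-4-hydroxycyclobut-2-en-1-one
Product: 5 2,3-bis(benzyloxy)-4-methoxycyclobut-2-en-1-one (racemic)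
Conditions: MeI, Ag2O, CaSO4, MeCN, 25 °C, dark
Reagents that add atoms: iodomethane, CI
Why: Purdie methylation, a silver-assisted O-alkylation under near-neutral conditions, is the usual way to cap 4-hydroxycyclobutenones without the base- or acid-induced ring cleavage and loss of alcohol to which they are prone.

Step 4
Reactants: 6 tetrahydrofuran; 7 triisopropylsilyl trifluoromethanesulfonate
Product: 9 (ethenyloxy)triisopropylsilane, via lithium ethenolate 8 (not isolated)
Conditions: n-BuLi, THF, 25 → 35 °C; then TIPSOTf, −78 → 0 °C
Reagents that add atoms: none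
Why: n-BuLi deprotonates tetrahydrofuran at C2 and the anion undergoes [3+2] cycloreversion to ethene and lithium ethenolate 8, which the hard silyl triflate captures on oxygen (enolate O-silylation).

Step 5
Reactants: 9 (ethenyloxy)triisopropylsilane
Product: 11 [(Z)-2-bromoethenyloxy]triisopropylsilane, via 1,2-dibromoethyl silyl ether 10 (not isolated)
Conditions: Br2, CH2Cl2, −78 °C; then Et3N, −78 → 25 °C
Reagents that add atoms: bromine, BrBr
Why: Electrophilic bromine addition to the enol ether, then amine-induced loss of HBr from the α-bromo ether (bromination–dehydrobromination, the classical entry to 2-bromovinyl ethers); the bulky silyl group should resist bromide attack at silicon, and the Z isomer is expected to predominate as it does for alkyl vinyl ethers.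

Step 6
Reactants: 11 [(Z)-2-bromoethenyloxy]triisopropylsilane
Product: 13 (triisopropylsilyloxy)ethyne, via lithium silyloxyacetylide 12 (not isolated)
Conditions: LiN(iPr)2 (2.2 equiv), THF, −78 °C; then aq. NH4Cl, −78 °C
Reagents that add atoms: none
Why: Anti-periplanar E2 dehydrobromination (H on the oxygen-bearing carbon and Br are trans in the Z isomer), the standard synthesis of alkynyl ethers; the excess amide holds the product as acetylide 12 until the cold quench, and the hindered silicon is not attacked by the amide.

Step 7
Reactants: 5 2,3-bis(benzyloxy)-4-methoxycyclobut-2-en-1-one; 13 (triisopropylsilyloxy)ethyne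
Product: 18 3,4-bis(benzyloxy)-2-methoxy-5-(triisopropylsilyloxy)phenol, via vinylketene 14 (not isolated), via alkenylcyclobutenone 15 (not isolated), via dienylketene 16 (not isolated), via cyclohexadienone 17 (not isolated)
Conditions: 13 (1.3 equiv), toluene, 80 → 110 °C, argon
Reagents that add atoms: none
Why: Danheiser benzannulation: heating opens 5 by conrotatory 4π cleavage of the C(=O)–CH(OMe) bond, the methoxy donor turning outward, to give vinylketene 14. The ynol ether 13 then adds across the ketene C=C bond in a polarised [2+2] step in which its nucleophilic CH carbon bonds to the ketene carbonyl carbon (C4a–C5) and its silyloxy carbon to the ketene α-carbon (C8–C8a), giving alkenylcyclobutenone 15. Compound 15 opens in a second 4π step, the benzyloxy donor on the sp3 carbon turning outward and the alkenyl group inward, which gives the Z dienylketene 16 needed for closure. Ring A is closed by thermal disrotatory 6π electrocyclisation between the ketene carbon (C5) and the methoxy-bearing terminus (C6), and dienone 17 tautomerises to phenol 18. The closest known reaction type is the benzannulation of cyclobutenones with silyloxyalkynes to resorcinol monosilyl ethers, together with the thermal ring expansion of squarate-derived 4-alkenylcyclobutenones. No stereocentre survives: those of 5, 15 and 17 are lost on aromatisation. The selectivity needed is the regiochemistry of the [2+2] step, secured by the polarisation of the ynol ether, and inward rotation of the alkenyl group, secured by the stronger outward preference of the oxygen donor. The expected outcome is OH at C5, OSi at C8a, OMe at C6 and OBn at C7 and C8.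

Step 8
Reactants: 18 3,4-bis(benzyloxy)-2-methoxy-5-(triisopropylsilyloxy)phenol
Product: 19 [2,3,5-tris(benzyloxy)-4-methoxyphenoxy]triisopropylsilane
Conditions: BnBr, K2CO3, Bu4NI (cat.), acetone, reflux
Reagents that add atoms: benzyl bromide, BrCc1ccccc1
Why: Williamson etherification of the only free hydroxyl (C5–OH, open on its C4a side); carbonate in acetone leaves the hindered aryl silyl ether intact.

Step 9
Reactants: 19 [2,3,5-tris(benzyloxy)-4-methoxyphenoxy]triisopropylsilane
Product: 20 2,3,5-tris(benzyloxy)-4-methoxyphenol
Conditions: Bu4NF, AcOH, THF, 0 °C, argon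
Reagents that add atoms: none
Why: Fluoride-driven Si–O cleavage (formation of the strong Si–F bond) frees the C8a hydroxyl; acetic acid buffers the very electron-rich phenoxide, which would otherwise be prone to air oxidation, and benzyl and methyl ethers are untouched.

Step 10
Reactants: 21 3-hydroxy-4,5-dimethoxybenzaldehyde
Product: 22 3-(benzyloxy)-4,5-dimethoxybenzaldehyde
Conditions: BnBr, K2CO3, DMF, 60 °C
Reagents that add atoms: benzyl bromide, BrCc1ccccc1
Why: Williamson etherification of the single phenol; the aldehyde is inert to carbonate.

Step 11
Reactants: 22 3-(benzyloxy)-4,5-dimethoxybenzaldehyde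
Product: 23 1-(benzyloxy)-2,3-dimethoxy-5-[2-(methylsulfanyl)-2-(methylsulfinyl)ethenyl]benzene (alkene geometry and sulfur configuration not controlled)
Conditions: MeS(O)CH2SMe, PhCH2NMe3OH (cat., 40% in MeOH), THF, reflux
Reagents that add atoms: methyl (methylsulfinyl)methyl sulfide, CSCS(C)=O
Why: Knoevenagel-type condensation: the CH2 group between sulfide and sulfoxide is deprotonated, adds to the aldehyde and water is lost; the ketene dithioacetal S-oxide is a masked arylacetic acid, and its geometry and sulfur configuration do not matter.

Step 12
Reactants: 23 1-(benzyloxy)-2,3-dimethoxy-5-[2-(methylsulfanyl)-2-(methylsulfinyl)ethenyl]benzene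
Product: 24 methyl 2-[3-(benzyloxy)-4,5-dimethoxyphenyl]acetate
Conditions: HCl, MeOH, 25 °C → reflux
Reagents that add atoms: methanol, CO
Why: Acid-promoted methanolysis of the ketene dithioacetal S-oxide (protonation at the benzylic carbon, addition of methanol, Pummerer-type transfer of the sulfoxide oxygen) gives the ester and MeSSMe, completing a one-carbon homologation of the aldehyde; aryl benzyl and methyl ethers are stable to HCl in methanol.

Step 13
Reactants: 24 methyl 2-[3-(benzyloxy)-4,5-dimethoxyphenyl]acetate
Product: 26 methyl (2Z)-2-[3-(benzyloxy)-4,5-dimethoxyphenyl]-3-(tosyloxy)prop-2-enoate, via sodium formyl-ester enolate 25 (not isolated)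
Conditions: NaH, HCO2Me, THF, 0 → 25 °C; evaporate; then TsCl, THF, 0 °C
Reagents that add atoms: methyl formate, COC=O; 4-toluenesulfonyl chloride, Cc1ccc(cc1)S(Cl)(=O)=O
Why: Crossed Claisen condensation with the non-enolisable formate, driven by deprotonation of the formyl ester to 25, then O-sulfonylation of the sodium-chelated enolate, which should pass its Z geometry to the enol tosylate; methanol is removed before TsCl is added.

Step 14
Reactants: 20 2,3,5-tris(benzyloxy)-4-methoxyphenol; 26 methyl (2Z)-2-[3-(benzyloxy)-4,5-dimethoxyphenyl]-3-(tosyloxy)prop-2-enoate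
Product: 27 methyl (2Z)-2-[3-(benzyloxy)-4,5-dimethoxyphenyl]-3-[2,3,5-tris(benzyloxy)-4-methoxyphenoxy]prop-2-enoate
Conditions: Cs2CO3, DMF (degassed), 0 → 25 °C
Reagents that add atoms: none
Why: Nucleophilic vinylic substitution by addition–elimination: the phenoxide adds to C3 of the acrylate and the ester-stabilised carbanion expels tosylate, forming O1–C2, as known for β-sulfonyloxy-α,β-unsaturated esters such as 4-tosyloxycoumarins with phenols; retention to the Z ether is expected because the leaving group departs before bond rotation.

Step 15
Reactants: 27 methyl (2Z)-2-[3-(benzyloxy)-4,5-dimethoxyphenyl]-3-[2,3,5-tris(benzyloxy)-4-methoxyphenoxy]prop-2-enoate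
Product: 28 (2Z)-2-[3-(benzyloxy)-4,5-dimethoxyphenyl]-3-[2,3,5-tris(benzyloxy)-4-methoxyphenoxy]prop-2-enoic acid
Conditions: LiOH, THF/MeOH/H2O, 25 °C; then 1 M HCl to pH 3
Reagents that add atoms: lithium hydroxide, [Li+].[OH-]
Why: Saponification by acyl attack of hydroxide; the aryloxy donor deactivates C3 towards conjugate displacement, as in the routine hydrolysis of 3-aryloxyacrylates on the way to chromones, and the aryl ethers are inert.

Step 16
Reactants: 28 (2Z)-2-[3-(benzyloxy)-4,5-dimethoxyphenyl]-3-[2,3,5-tris(benzyloxy)-4-methoxyphenoxy]prop-2-enoic acid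
Product: 30 5,7,8-tris(benzyloxy)-3-[3-(benzyloxy)-4,5-dimethoxyphenyl]-6-methoxy-4H-chromen-4-one, via mixed trifluoroacetic anhydride 29 (not isolated)
Conditions: (CF3CO)2O, CH2Cl2, 0 → 25 °C
Reagents that add atoms: none
Why: Intramolecular Friedel–Crafts acylation through the mixed anhydride: the acyl carbon is held over C4a, the only unsubstituted position of ring A and activated by ortho and para oxygens, so ring C closes as a six-membered ring without a Lewis acid, which spares the benzyl ethers; this is the usual closure of 3-aryloxyacrylic acids to chromones.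

Step 17
Reactants: 30 5,7,8-tris(benzyloxy)-3-[3-(benzyloxy)-4,5-dimethoxyphenyl]-6-methoxy-4H-chromen-4-one
Product: 31 5,7,8-trihydroxy-3-(3-hydroxy-4,5-dimethoxyphenyl)-6-methoxy-4H-chromen-4-one
Conditions: H2 (1 atm), Pd/C, EtOAc/MeOH, 25 °C; filtration and concentration under argon
Reagents that add atoms: none
Why: Hydrogenolysis of the four O–benzyl bonds on Pd/C; aryl methyl ethers and the vinylogous-ester C2=C3 bond should survive 1 atm H2 if the reaction is stopped after four equivalents are taken up, and neutral reducing conditions with argon work-up protect the 5,8-hydroquinone.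

## Compound list

1 | squaric acid (3,4-dihydroxycyclobut-3-ene-1,2-dione) | OC1=C(O)C(=O)C1=O | starting material
2 | benzyl alcohol | OCc1ccccc1 | starting material
3 | dibenzyl squarate (3,4-bis(benzyloxy)cyclobut-3-ene-1,2-dione) | O=C1C(=O)C(OCc2ccccc2)=C1OCc1ccccc1 | intermediate
4 | 2,3-bis(benzyloxy)-4-hydroxycyclobut-2-en-1-one (racemic) | OC1C(OCc2ccccc2)=C(OCc2ccccc2)C1=O | intermediate
5 | 2,3-bis(benzyloxy)-4-methoxycyclobut-2-en-1-one (racemic) | COC1C(OCc2ccccc2)=C(OCc2ccccc2)C1=O | intermediate
6 | tetrahydrofuran | C1CCOC1 | starting material
7 | triisopropylsilyl trifluoromethanesulfonate | CC(C)[Si](OS(=O)(=O)C(F)(F)F)(C(C)C)C(C)C | starting material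
8 | lithium ethenolate | [Li+].[O-]C=C | intermediate (not isolated)
9 | (ethenyloxy)triisopropylsilane | C=CO[Si](C(C)C)(C(C)C)C(C)C | intermediate
10 | (1,2-dibromoethoxy)triisopropylsilane (racemic) | BrCC(Br)O[Si](C(C)C)(C(C)C)C(C)C | intermediate (not isolated)
11 | [(Z)-2-bromoethenyloxy]triisopropylsilane | Br/C=C\O[Si](C(C)C)(C(C)C)C(C)C | intermediate
12 | lithium (triisopropylsilyloxy)ethynide | [Li]C#CO[Si](C(C)C)(C(C)C)C(C)C | intermediate (not isolated)
13 | (triisopropylsilyloxy)ethyne | C#CO[Si](C(C)C)(C(C)C)C(C)C | intermediate
14 | (3Z)-2,3-bis(benzyloxy)-4-methoxybuta-1,3-dien-1-one (vinylketene) | O=C=C(OCc1ccccc1)/C(OCc1ccccc1)=C/OC | intermediate (not isolated)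
15 | 4-(benzyloxy)-4-[(Z)-1-(benzyloxy)-2-methoxyethenyl]-3-(triisopropylsilyloxy)cyclobut-2-en-1-one (racemic) | O=C1C=C(O[Si](C(C)C)(C(C)C)C(C)C)C1(OCc2ccccc2)/C(OCc2ccccc2)=C/OC | intermediate (not isolated)
16 | (3Z,5Z)-4,5-bis(benzyloxy)-6-methoxy-3-(triisopropylsilyloxy)hexa-1,3,5-trien-1-one (dienylketene) | O=C=C/C(O[Si](C(C)C)(C(C)C)C(C)C)=C(OCc1ccccc1)\C(OCc1ccccc1)=C\OC | intermediate (not isolated)
17 | 4,5-bis(benzyloxy)-6-methoxy-3-(triisopropylsilyloxy)cyclohexa-2,4-dien-1-one (racemic) | O=C1C=C(O[Si](C(C)C)(C(C)C)C(C)C)C(OCc2ccccc2)=C(OCc2ccccc2)C1OC | intermediate (not isolated)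
18 | 3,4-bis(benzyloxy)-2-methoxy-5-(triisopropylsilyloxy)phenol | COc1c(O)cc(O[Si](C(C)C)(C(C)C)C(C)C)c(OCc2ccccc2)c1OCc1ccccc1 | intermediate
19 | [2,3,5-tris(benzyloxy)-4-methoxyphenoxy]triisopropylsilane | COc1c(OCc2ccccc2)cc(O[Si](C(C)C)(C(C)C)C(C)C)c(OCc2ccccc2)c1OCc1ccccc1 | intermediate
20 | 2,3,5-tris(benzyloxy)-4-methoxyphenol | COc1c(OCc2ccccc2)cc(O)c(OCc2ccccc2)c1OCc1ccccc1 | intermediate
21 | 3-hydroxy-4,5-dimethoxybenzaldehyde | COc1cc(C=O)cc(O)c1OC | starting material
22 | 3-(benzyloxy)-4,5-dimethoxybenzaldehyde | COc1cc(C=O)cc(OCc2ccccc2)c1OC | intermediate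
23 | 1-(benzyloxy)-2,3-dimethoxy-5-[2-(methylsulfanyl)-2-(methylsulfinyl)ethenyl]benzene (geometry and sulfur configuration not controlled) | COc1cc(C=C(SC)S(C)=O)cc(OCc2ccccc2)c1OC | intermediate
24 | methyl 2-[3-(benzyloxy)-4,5-dimethoxyphenyl]acetate | COC(=O)Cc1cc(OC)c(OC)c(OCc2ccccc2)c1 | intermediate
25 | sodium (1Z)-2-[3-(benzyloxy)-4,5-dimethoxyphenyl]-3-methoxy-3-oxoprop-1-en-1-olate | [Na+].[O-]/C=C(\C(=O)OC)c1cc(OC)c(OC)c(OCc2ccccc2)c1 | intermediate (not isolated)
26 | methyl (2Z)-2-[3-(benzyloxy)-4,5-dimethoxyphenyl]-3-(tosyloxy)prop-2-enoate | COC(=O)/C(=C\OS(=O)(=O)c1ccc(C)cc1)c1cc(OC)c(OC)c(OCc2ccccc2)c1 | intermediate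
27 | methyl (2Z)-2-[3-(benzyloxy)-4,5-dimethoxyphenyl]-3-[2,3,5-tris(benzyloxy)-4-methoxyphenoxy]prop-2-enoate | COC(=O)/C(=C\Oc1cc(OCc2ccccc2)c(OC)c(OCc2ccccc2)c1OCc1ccccc1)c1cc(OC)c(OC)c(OCc2ccccc2)c1 | intermediate
28 | (2Z)-2-[3-(benzyloxy)-4,5-dimethoxyphenyl]-3-[2,3,5-tris(benzyloxy)-4-methoxyphenoxy]prop-2-enoic acid | OC(=O)/C(=C\Oc1cc(OCc2ccccc2)c(OC)c(OCc2ccccc2)c1OCc1ccccc1)c1cc(OC)c(OC)c(OCc2ccccc2)c1 | intermediate
29 | (2Z)-2-[3-(benzyloxy)-4,5-dimethoxyphenyl]-3-[2,3,5-tris(benzyloxy)-4-methoxyphenoxy]prop-2-enoic trifluoroacetic anhydride | FC(F)(F)C(=O)OC(=O)/C(=C\Oc1cc(OCc2ccccc2)c(OC)c(OCc2ccccc2)c1OCc1ccccc1)c1cc(OC)c(OC)c(OCc2ccccc2)c1 | intermediate (not isolated)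
30 | 5,7,8-tris(benzyloxy)-3-[3-(benzyloxy)-4,5-dimethoxyphenyl]-6-methoxy-4H-chromen-4-one | COc1cc(-c2coc3c(OCc4ccccc4)c(OCc4ccccc4)c(OC)c(OCc4ccccc4)c3c2=O)cc(OCc2ccccc2)c1OC | intermediate
31 | 5,7,8-trihydroxy-3-(3-hydroxy-4,5-dimethoxyphenyl)-6-methoxy-4H-chromen-4-one | COc1cc(-c2coc3c(O)c(O)c(OC)c(O)c3c2=O)cc(O)c1OC | target

## Step count and least certain steps

Total: 17 steps. Longest linear sequence: 10 steps (steps 1, 2, 3, 7, 8, 9, 14, 15, 16, 17 from squaric acid; the alkyne branch through steps 4, 5, 6 is equally long).

**Step 7 (key step).** Capture of vinylketene 14 by the alkyne may lose out to self-condensation of the donor-rich ketene, to its reclosure, or to acylation of the product phenol by a second ketene; the silyl ether may also be shed at 110 °C. The fallback builds the same ring by a Moore-type ring expansion, in which an intramolecular 6π closure replaces the intermolecular [2+2] step. It sets out from dibenzyl squarate 3. Addition of 1-(methoxymethoxy)vinyllithium (from methoxymethyl vinyl ether and s-BuLi, THF, −78 °C) should give 2,3-bis(benzyloxy)-4-hydroxy-4-[1-(methoxymethoxy)ethenyl]cyclobut-2-en-1-one F1. The tertiary hydroxyl is methylated (MeI, Ag2O, K2CO3) to 2,3-bis(benzyloxy)-4-methoxy-4-[1-(methoxymethoxy)ethenyl]cyclobut-2-en-1-one F2. Heating F2 in toluene should open the ring with the methoxy group outward and close the dienylketene to 2,3-bis(benzyloxy)-4-methoxy-5-(methoxymethoxy)phenol F3, in which the ketene oxygen is the free C8a hydroxyl, the methylated carbinol carbon is C6 and the vinyl ether carbon is C5. Silylation of F3 with 7 and 2,6-lutidine gives [2,3-bis(benzyloxy)-4-methoxy-5-(methoxymethoxy)phenoxy]triisopropylsilane F4, and removal of the methoxymethyl group (HCl, MeOH, 25–40 °C) rejoins the route at 18. This detour also makes steps 2 to 6 unnecessary.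

**Step 5.** Bromide may attack silicon at the α-bromo oxocarbenium stage, so that the silyl group is lost instead of HBr, and the E/Z control may be poor. The fallback sets out from 7: bromoacetaldehyde F5, set free from its commercial diethyl acetal with aqueous acid and dried in CH2Cl2, is treated with 7 and Et3N at 0 °C. O-Silylation of the α-halo aldehyde under soft enolisation should give the Z enol ether and rejoin the route at 11.

**Step 14.** The phenoxide may attack the sulfonyl sulfur (sulfonyl transfer) instead of C3, and the electron-rich phenoxide may be oxidised by traces of air. The fallback sets out from enolate 25 (made from 24 as in step 13). Treatment with (COCl)2 and a little DMF in CH2Cl2 converts it into methyl 2-[3-(benzyloxy)-4,5-dimethoxyphenyl]-3-chloroprop-2-enoate F6 (E/Z mixture), a vinylogous acid chloride with no second electrophilic centre. Phenol 20 with Cs2CO3 in DMF displaces chloride, and the route is rejoined at 27.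

**Step 16.** The donor-stabilised mixed anhydride may be too weak an electrophile without a stronger acid, and stronger acids begin to cleave benzyl ethers and transfer benzyl groups to ring carbons. The fallback inverts the roles, making C4a the nucleophile, and sets out from 20. Iodination at C4a with N-iodosuccinimide in MeCN at 0 °C gives 2,3,5-tris(benzyloxy)-6-iodo-4-methoxyphenol F7. Coupling with 26 as in step 14 gives methyl (2Z)-2-[3-(benzyloxy)-4,5-dimethoxyphenyl]-3-[2,3,5-tris(benzyloxy)-6-iodo-4-methoxyphenoxy]prop-2-enoate F8. Iodine–lithium exchange with n-BuLi in THF at −100 °C and attack of the aryllithium on the neighbouring methyl ester (Parham cyclisation) closes ring C with loss of methoxide and rejoins the route at 30.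

**Step 17.** Hydrogenation may go on to saturate C2=C3, the hindered C5 and C8 ethers may cleave slowly, and the freed hydroquinone may oxidise during work-up. The fallback goes from 30 directly to 31 with BCl3 and pentamethylbenzene as benzyl cation trap in CH2Cl2 at −78 °C. This Lewis acid debenzylation cannot touch the C2=C3 bond, should leave aryl methyl ethers alone at that temperature, and keeps the work-up acidic and oxygen-free; it makes no new compound.

## Further compounds

F1 | step 7 | 2,3-bis(benzyloxy)-4-hydroxy-4-[1-(methoxymethoxy)ethenyl]cyclobut-2-en-1-one (racemic) | C=C(OCOC)C1(O)C(OCc2ccccc2)=C(OCc2ccccc2)C1=O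
F2 | step 7 | 2,3-bis(benzyloxy)-4-methoxy-4-[1-(methoxymethoxy)ethenyl]cyclobut-2-en-1-one (racemic) | C=C(OCOC)C1(OC)C(OCc2ccccc2)=C(OCc2ccccc2)C1=O
F3 | step 7 | 2,3-bis(benzyloxy)-4-methoxy-5-(methoxymethoxy)phenol | COCOc1cc(O)c(OCc2ccccc2)c(OCc2ccccc2)c1OC
F4 | step 7 | [2,3-bis(benzyloxy)-4-methoxy-5-(methoxymethoxy)phenoxy]triisopropylsilane | COCOc1cc(O[Si](C(C)C)(C(C)C)C(C)C)c(OCc2ccccc2)c(OCc2ccccc2)c1OC
F5 | step 5 | bromoacetaldehyde | BrCC=O
F6 | step 14 | methyl 2-[3-(benzyloxy)-4,5-dimethoxyphenyl]-3-chloroprop-2-enoate (E/Z mixture) | COC(=O)C(=CCl)c1cc(OC)c(OC)c(OCc2ccccc2)c1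
F7 | step 16 | 2,3,5-tris(benzyloxy)-6-iodo-4-methoxyphenol | COc1c(OCc2ccccc2)c(I)c(O)c(OCc2ccccc2)c1OCc1ccccc1
F8 | step 16 | methyl (2Z)-2-[3-(benzyloxy)-4,5-dimethoxyphenyl]-3-[2,3,5-tris(benzyloxy)-6-iodo-4-methoxyphenoxy]prop-2-enoate | COC(=O)/C(=C\Oc1c(I)c(OCc2ccccc2)c(OC)c(OCc2ccccc2)c1OCc1ccccc1)c1cc(OC)c(OC)c(OCc2ccccc2)c1
F0 | step 17 | none | none
A1 | alternative 1 | 1-[3,4,6-tris(benzyloxy)-5-methoxy-2-(methoxymethoxy)phenyl]-2-[3-(benzyloxy)-4,5-dimethoxyphenyl]prop-2-en-1-one | COCOc1c(C(=O)C(=C)c2cc(OCc3ccccc3)c(OC)c(OC)c2)c(OCc2ccccc2)c(OC)c(OCc2ccccc2)c1OCc1ccccc1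
A2 | alternative 1 | 1,2,4-tris(benzyloxy)-5-iodo-3-methoxy-6-(methoxymethoxy)benzene | COCOc1c(I)c(OCc2ccccc2)c(OC)c(OCc2ccccc2)c1OCc1ccccc1
A3 | alternative 1 | 2-{1-[3-(benzyloxy)-4,5-dimethoxyphenyl]ethenyl}-4,4,5,5-tetramethyl-1,3,2-dioxaborolane | C=C(B1OC(C)(C)C(C)(C)O1)c1cc(OCc2ccccc2)c(OC)c(OC)c1
A4 | alternative 2 | 7-tert-butoxy-5,8-dihydroxy-6-methoxy-3-[3-(benzyloxy)-4,5-dimethoxyphenyl]-4H-chromen-4-one | COc1c(O)c2c(=O)c(-c3cc(OCc4ccccc4)c(OC)c(OC)c3)coc2c(O)c1OC(C)(C)C
A5 | alternative 2 | 2-tert-butoxy-4-hydroxy-3-methoxy-4-{5-[3-(benzyloxy)-4,5-dimethoxyphenyl]-4-oxo-4H-pyran-3-yl}cyclobut-2-en-1-one (racemic) | COC1=C(OC(C)(C)C)C(=O)C1(O)c1cocc(-c2cc(OCc3ccccc3)c(OC)c(OC)c2)c1=O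
A6 | alternative 2 | 3-tert-butoxy-4-methoxycyclobut-3-ene-1,2-dione | COC1=C(OC(C)(C)C)C(=O)C1=O
A7 | alternative 2 | 3-[3-(benzyloxy)-4,5-dimethoxyphenyl]-5-lithio-4H-pyran-4-one | [Li]c1cocc(-c2cc(OCc3ccccc3)c(OC)c(OC)c2)c1=O
A8 | alternative 3 | 7-(benzyloxy)-3-[3-(benzyloxy)-4,5-dimethoxyphenyl]-5,8-dihydroxy-6-methoxy-4H-chromen-4-one | COc1c(OCc2ccccc2)c(O)c2occ(-c3cc(OCc4ccccc4)c(OC)c(OC)c3)c(=O)c2c1O
A9 | alternative 3 | 1-[4-(benzyloxy)-2,3,5-trimethoxyphenyl]-2-[3-(benzyloxy)-4,5-dimethoxyphenyl]-3-hydroxyprop-2-en-1-one | COc1cc(C(=O)C(=CO)c2cc(OCc3ccccc3)c(OC)c(OC)c2)c(OC)c(OC)c1OCc1ccccc1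
A10 | alternative 3 | 2-(benzyloxy)-5-{2-[3-(benzyloxy)-4,5-dimethoxyphenyl]-3-hydroxyprop-2-enoyl}-3-methoxycyclohexa-2,5-diene-1,4-dione | COC1=C(OCc2ccccc2)C(=O)C=C(C(=O)C(=CO)c2cc(OCc3ccccc3)c(OC)c(OC)c2)C1=O
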